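**Retrosynthetic overview**
1. The target is 4,5-di-O-vanilloyl-(−)-quinic acid. The last step is a global hydrogenolysis, preceded by two single acylations of a benzyl 1-O-benzylquinate: O5 while the cis-3,4-diol is masked as a boronate, then O4 by borinic-acid catalysis at the equatorial oxygen of that diol.
2. Key disconnection: the C3–C4 bond of the cyclohexane, giving an acyclic 1,6-dialdehyde (C3 and C4 as CHO) with only C1 and C5 as stereocentres. Forward, one SmI2 pinacol cyclisation closes the only carbocycle and sets C3 and C4 with both oxygens in place.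
3. Enabling feature: C3 and C4 are adjacent ring carbons that both bear oxygen, O3 and O4 are cis, and O4 is trans to the oxygen on neighbouring C5. This cis-1,2-diol anti to an α-alkoxy group is the native outcome of a samarium-chelated ketyl–aldehyde closure.
4. The dialdehyde comes from a γ-lactone template: C7, C1, C2, C3 from pent-4-enoic acid; C6, C5, C4 from (R)-trityl glycidyl ether, which supplies the C5 stereocentre. Enolate hydroxylation anti to the C5 side chain sets C1.
5. Ring order: temporary γ-butyrolactone (C7–C1–C6–C5–O5, step 1), opened in step 4, then cyclohexane C1–C6 (step 9). Both arenes are bought intact.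

Key step: step 9

Remark: ring atoms keep the (−)-quinic acid numbers throughout, also in acyclic intermediates (C1 quaternary, C7 carboxyl carbon, O3 cis to O4, O5 trans to O4); Tr = triphenylmethyl, TBS = tert-butyldimethylsilyl, Bn = benzyl.

**Route**

Step 1
Reactants: 1 pent-4-enoic acid; 2 (R)-trityl glycidyl ether [(R)-2-[(trityloxy)methyl]oxirane]
Product: 4 (5R)-3-allyl-5-[(trityloxy)methyl]dihydrofuran-2(3H)-one (C3 epimers), via hydroxy acid 3 (not isolated)
Conditions: LiN(iPr)2 (2.2 equiv), THF/DMPU, 0 °C; then 2, 0 → 40 °C; dilute HCl to pH 4; PPTS (cat.), toluene, 70 °C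
Reagents that add atoms: none
Why: The enediolate dianion of 1 should open the epoxide of 2 at its unhindered CH2 terminus (SN2 epoxide alkylation) and the γ-hydroxy acid lactonises on mild acid treatment; the C5 stereocentre of 2 is not touched, and the C3 epimer mixture is irrelevant because C3 is enolised in step 2.

Step 2
Reactants: 4 (5R)-3-allyl-5-[(trityloxy)methyl]dihydrofuran-2(3H)-one
Product: 5 (3S,5R)-3-allyl-3-hydroxy-5-[(trityloxy)methyl]dihydrofuran-2(3H)-one
Conditions: KN(SiMe3)2, THF, −78 °C; then 3-phenyl-2-(phenylsulfonyl)oxaziridine, −78 °C; AcOH quench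
Reagents that add atoms: 3-phenyl-2-(phenylsulfonyl)oxaziridine (Davis oxaziridine), O=S(=O)(c1ccccc1)N1OC1c1ccccc1
Why: Davis enolate hydroxylation: the oxaziridine oxygen should attack the planar potassium enolate on the face opposite the bulky C5 CH2OTr group, so the new tertiary hydroxyl (C1 of the target) comes out trans to that substituent by 1,3-induction across the γ-lactone.

Step 3
Reactants: 5 (3S,5R)-3-allyl-3-hydroxy-5-[(trityloxy)methyl]dihydrofuran-2(3H)-one
Product: 6 (3S,5R)-3-allyl-3-(benzyloxy)-5-[(trityloxy)methyl]dihydrofuran-2(3H)-one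
Conditions: NaH, BnBr, Bu4NI (cat.), THF/DMF, 0 °C → rt
Reagents that add atoms: benzyl bromide, BrCc1ccccc1
Why: Williamson etherification of the tertiary alkoxide; the lactone has no α-hydrogen left, so it cannot epimerise, and the ether keeps O1 from forming a lactol with the later C4 aldehyde.

Step 4
Reactants: 6 (3S,5R)-3-allyl-3-(benzyloxy)-5-[(trityloxy)methyl]dihydrofuran-2(3H)-one
Product: 9 (2S,4R)-2-allyl-2-(benzyloxy)-4-[(tert-butyldimethylsilyl)oxy]-5-(trityloxy)pentanoic acid, via lithium hydroxy carboxylate 7 (not isolated), via bis-silyl compound 8 (not isolated)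
Conditions: LiOH·H2O, THF/H2O, rt; concentrate; TBSCl, imidazole, DMF, rt; then THF/H2O, AcOH (cat.), rt
Reagents that add atoms: lithium hydroxide, [Li+].[OH-]; tert-butyldimethylsilyl chloride, CC(C)(C)[Si](C)(C)Cl
Why: Lactone saponification, exhaustive silylation of the hydroxy carboxylate and selective hydrolysis of the labile silyl ester is the standard way to hold a γ-hydroxy acid open without relactonisation; no stereocentre is touched.

Step 5
Reactants: 9 (2S,4R)-2-allyl-2-(benzyloxy)-4-[(tert-butyldimethylsilyl)oxy]-5-(trityloxy)pentanoic acid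
Product: 10 benzyl (2S,4R)-2-allyl-2-(benzyloxy)-4-[(tert-butyldimethylsilyl)oxy]-5-(trityloxy)pentanoate
Conditions: BnBr, KHCO3, DMF, rt
Reagents that add atoms: benzyl bromide, BrCc1ccccc1
Why: Carboxylate O-alkylation (SN2 at the benzylic carbon) under weakly basic conditions gives an ester that the final hydrogenolysis can remove.

Step 6
Reactants: 10 benzyl (2S,4R)-2-allyl-2-(benzyloxy)-4-[(tert-butyldimethylsilyl)oxy]-5-(trityloxy)pentanoate
Product: 11 benzyl (2S,4R)-2-allyl-2-(benzyloxy)-4-[(tert-butyldimethylsilyl)oxy]-5-hydroxypentanoate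
Conditions: ZnBr2, CH2Cl2/MeOH, 0 °C → rt
Reagents that add atoms: none
Why: Lewis-acid detritylation (ionisation to the trityl cation, trapped by methanol) should be selective for the primary trityl ether over the secondary TBS ether and the benzyl groups.

Step 7
Reactants: 11 benzyl (2S,4R)-2-allyl-2-(benzyloxy)-4-[(tert-butyldimethylsilyl)oxy]-5-hydroxypentanoate
Product: 12 benzyl (2S,4R)-2-allyl-2-(benzyloxy)-4-[(tert-butyldimethylsilyl)oxy]-5-oxopentanoate
Conditions: Dess–Martin periodinane, CH2Cl2, 0 °C → rt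
Reagents that add atoms: none
Why: Dess–Martin oxidation of the primary alcohol under near-neutral conditions should preserve the α-silyloxy stereocentre (C5).

Step 8
Reactants: 12 benzyl (2S,4R)-2-allyl-2-(benzyloxy)-4-[(tert-butyldimethylsilyl)oxy]-5-oxopentanoate
Product: 13 benzyl (2R,4R)-2-(benzyloxy)-4-[(tert-butyldimethylsilyl)oxy]-5-oxo-2-(2-oxoethyl)pentanoate
Conditions: O3, CH2Cl2, −78 °C; then PPh3, −78 °C → rt; used crude at once
Reagents that add atoms: ozone, [O-][O+]=O
Why: Ozonolysis of the terminal alkene with reductive work-up unveils the C3 aldehyde under neutral conditions, so the sensitive 1,6-dialdehyde is made last and neither stereocentre is at risk.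

Step 9
Reactants: 13 benzyl (2R,4R)-2-(benzyloxy)-4-[(tert-butyldimethylsilyl)oxy]-5-oxo-2-(2-oxoethyl)pentanoate
Product: 14 benzyl 1-O-benzyl-5-O-(tert-butyldimethylsilyl)quinate [benzyl (1S,3R,4R,5R)-1-(benzyloxy)-5-[(tert-butyldimethylsilyl)oxy]-3,4-dihydroxycyclohexane-1-carboxylate]
Conditions: SmI2 (3 equiv, 0.1 M in THF), t-BuOH (3 equiv), THF, −78 → −20 °C; pH 7 buffer
Reagents that add atoms: none
Why: Samarium diiodide pinacol cyclisation: electron transfer from divalent samarium to the more electrophilic α-silyloxy aldehyde (C4) gives a metal-bound ketyl that adds to the C3 aldehyde held on the same samarium, and a second electron transfer with protonation delivers the diol. The closest known reaction type is the SmI2-promoted pinacol closure of carbohydrate-derived α-alkoxy 1,6-dialdehydes to cyclitols. The cyclohexane ring C1–C6 closes in a 6-exo-trig mode (ketyl carbon C4 onto the carbonyl carbon C3, its oxygen exocyclic). C3 and C4 are set together: chelation of both oxygens to one trivalent samarium in a chair-like transition state should enforce the cis-3,4-diol, and O4 is placed anti to the C5 silyloxy group to avoid steric and dipolar repulsion with the metal-bound ketyl oxygen (substrate control from C5). The step needs cis/anti diastereoselectivity and chemoselectivity for aldehyde over ester: the first is secured by the single α-oxygenated stereocentre next to C4 and the 1,6-spacing that allows the chelated chair, the second by working at low temperature without HMPA so the α-benzyloxy benzyl ester is not reduced. A silyl shift from O5 to O4 on the samarium alkoxide would be harmless because step 10 removes the silyl group.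

Step 10
Reactants: 14 benzyl 1-O-benzyl-5-O-(tert-butyldimethylsilyl)quinate
Product: 15 benzyl 1-O-benzylquinate [benzyl 1-(benzyloxy)-3,4,5-trihydroxycyclohexane-1-carboxylate with the (−)-quinic acid configuration]
Conditions: HF·pyridine, pyridine/THF, 0 °C → rt
Reagents that add atoms: none
Why: Fluoride desilylation under mildly acidic conditions should free O5 without the base-induced lactonisation of O5 onto the cis benzyl ester.

Step 11
Reactants: 16 4-(benzyloxy)-3-methoxybenzoic acid
Product: 17 4-(benzyloxy)-3-methoxybenzoyl chloride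
Conditions: (COCl)2, DMF (cat.), CH2Cl2, 0 °C → rt
Reagents that add atoms: oxalyl chloride, O=C(Cl)C(Cl)=O
Why: Standard Vilsmeier-catalysed acid chloride formation; the benzyl ether masks the phenol of the vanilloyl unit.

Step 12
Reactants: 15 benzyl 1-O-benzylquinate; 17 4-(benzyloxy)-3-methoxybenzoyl chloride
Product: 20 benzyl 1-O-benzyl-5-O-[4-(benzyloxy)-3-methoxybenzoyl]quinate, via 3,4-O-phenylboronate 18 (not isolated), via acylated boronate 19 (not isolated)
Conditions: PhB(OH)2, 4 Å MS, CH2Cl2, rt; then 17, pyridine, DMAP (cat.), 0 °C → rt; then pinacol, rt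
Reagents that add atoms: none
Why: Transient boronate protection: phenylboronic acid should condense selectively with the cis-3,4-diol to a five-membered boronate, leaving O5–H as the only free hydroxyl for DMAP-catalysed acylation, and transesterification with pinacol then frees the diol.

Step 13
Reactants: 20 benzyl 1-O-benzyl-5-O-[4-(benzyloxy)-3-methoxybenzoyl]quinate; 17 4-(benzyloxy)-3-methoxybenzoyl chloride
Product: 21 benzyl 1-O-benzyl-4,5-bis-O-[4-(benzyloxy)-3-methoxybenzoyl]quinate
Conditions: 17, 2-aminoethyl diphenylborinate Ph2BOCH2CH2NH2 (10 mol %), iPr2NEt, MeCN, rt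
Reagents that add atoms: none
Why: Borinic-acid-catalysed regioselective acylation of a cis-1,2-diol: the tetracoordinate diphenylborinate of the 3,4-diol should be acylated at the equatorial oxygen O4, leaving free the axial O3–H, which is syn-axial to the C1 benzyloxy group.

Step 14
Reactants: 21 benzyl 1-O-benzyl-4,5-bis-O-[4-(benzyloxy)-3-methoxybenzoyl]quinate
Product: 22 Burkinabin C [4,5-di-O-vanilloyl-(−)-quinic acid; (1S,3R,4R,5R)-1,3-dihydroxy-4,5-bis[(4-hydroxy-3-methoxybenzoyl)oxy]cyclohexane-1-carboxylic acid]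
Conditions: H2 (1 atm), Pd(OH)2/C, EtOAc/THF, rt
Reagents that add atoms: none
Why: Catalytic hydrogenolysis should cleave the benzyl ester, the tertiary benzyl ether and both aryl benzyl ethers under neutral conditions in which the two vanilloyl esters neither cleave nor migrate.

**Compound list**
1 | pent-4-enoic acid | C=CCCC(=O)O | starting material
2 | (R)-trityl glycidyl ether | C1O[C@H]1COC(c2ccccc2)(c3ccccc3)c4ccccc4 | starting material
3 | (4R)-2-allyl-4-hydroxy-5-(trityloxy)pentanoic acid (C2 epimers) | OC(=O)C(CC=C)C[C@@H](O)COC(c1ccccc1)(c2ccccc2)c3ccccc3 | intermediate (not isolated)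
4 | (5R)-3-allyl-5-[(trityloxy)methyl]dihydrofuran-2(3H)-one (C3 epimers) | O=C1O[C@@H](COC(c2ccccc2)(c3ccccc3)c4ccccc4)CC1CC=C | intermediate
5 | (3S,5R)-3-allyl-3-hydroxy-5-[(trityloxy)methyl]dihydrofuran-2(3H)-one | O=C1O[C@@H](COC(c2ccccc2)(c3ccccc3)c4ccccc4)C[C@@]1(O)CC=C | intermediate
6 | (3S,5R)-3-allyl-3-(benzyloxy)-5-[(trityloxy)methyl]dihydrofuran-2(3H)-one | O=C1O[C@@H](COC(c2ccccc2)(c3ccccc3)c4ccccc4)C[C@@]1(OCc5ccccc5)CC=C | intermediate
7 | lithium (2S,4R)-2-allyl-2-(benzyloxy)-4-hydroxy-5-(trityloxy)pentanoate | [Li+].[O-]C(=O)[C@](OCc1ccccc1)(CC=C)C[C@@H](O)COC(c2ccccc2)(c3ccccc3)c4ccccc4 | intermediate (not isolated)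
8 | tert-butyldimethylsilyl (2S,4R)-2-allyl-2-(benzyloxy)-4-[(tert-butyldimethylsilyl)oxy]-5-(trityloxy)pentanoate | CC(C)(C)[Si](C)(C)OC(=O)[C@](OCc1ccccc1)(CC=C)C[C@@H](O[Si](C)(C)C(C)(C)C)COC(c2ccccc2)(c3ccccc3)c4ccccc4 | intermediate (not isolated)
9 | (2S,4R)-2-allyl-2-(benzyloxy)-4-[(tert-butyldimethylsilyl)oxy]-5-(trityloxy)pentanoic acid | OC(=O)[C@](OCc1ccccc1)(CC=C)C[C@@H](O[Si](C)(C)C(C)(C)C)COC(c2ccccc2)(c3ccccc3)c4ccccc4 | intermediate
10 | benzyl (2S,4R)-2-allyl-2-(benzyloxy)-4-[(tert-butyldimethylsilyl)oxy]-5-(trityloxy)pentanoate | O=C(OCc1ccccc1)[C@](OCc2ccccc2)(CC=C)C[C@@H](O[Si](C)(C)C(C)(C)C)COC(c3ccccc3)(c4ccccc4)c5ccccc5 | intermediate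
11 | benzyl (2S,4R)-2-allyl-2-(benzyloxy)-4-[(tert-butyldimethylsilyl)oxy]-5-hydroxypentanoate | O=C(OCc1ccccc1)[C@](OCc2ccccc2)(CC=C)C[C@@H](O[Si](C)(C)C(C)(C)C)CO | intermediate
12 | benzyl (2S,4R)-2-allyl-2-(benzyloxy)-4-[(tert-butyldimethylsilyl)oxy]-5-oxopentanoate | O=C(OCc1ccccc1)[C@](OCc2ccccc2)(CC=C)C[C@@H](O[Si](C)(C)C(C)(C)C)C=O | intermediate
13 | benzyl (2R,4R)-2-(benzyloxy)-4-[(tert-butyldimethylsilyl)oxy]-5-oxo-2-(2-oxoethyl)pentanoate | O=C(OCc1ccccc1)[C@](OCc2ccccc2)(CC=O)C[C@@H](O[Si](C)(C)C(C)(C)C)C=O | intermediate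
14 | benzyl 1-O-benzyl-5-O-(tert-butyldimethylsilyl)quinate [(1S,3R,4R,5R)] | O=C(OCc1ccccc1)[C@]3(OCc2ccccc2)C[C@@H](O)[C@@H](O)[C@H](O[Si](C)(C)C(C)(C)C)C3 | intermediate
15 | benzyl 1-O-benzylquinate | O=C(OCc1ccccc1)[C@]3(OCc2ccccc2)C[C@@H](O)[C@@H](O)[C@H](O)C3 | intermediate
16 | 4-(benzyloxy)-3-methoxybenzoic acid | COc1cc(C(=O)O)ccc1OCc2ccccc2 | starting material
17 | 4-(benzyloxy)-3-methoxybenzoyl chloride | COc1cc(C(Cl)=O)ccc1OCc2ccccc2 | intermediate
18 | benzyl 1-O-benzyl-3,4-O-(phenylboranediyl)quinate | O=C(OCc1ccccc1)[C@]3(OCc2ccccc2)C[C@H]4OB(c5ccccc5)O[C@H]4[C@H](O)C3 | intermediate (not isolated)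
19 | benzyl 1-O-benzyl-5-O-[4-(benzyloxy)-3-methoxybenzoyl]-3,4-O-(phenylboranediyl)quinate | O=C(OCc1ccccc1)[C@]3(OCc2ccccc2)C[C@H]4OB(c5ccccc5)O[C@H]4[C@H](OC(=O)c6ccc(OCc7ccccc7)c(OC)c6)C3 | intermediate (not isolated)
20 | benzyl 1-O-benzyl-5-O-[4-(benzyloxy)-3-methoxybenzoyl]quinate | O=C(OCc1ccccc1)[C@]3(OCc2ccccc2)C[C@@H](O)[C@@H](O)[C@H](OC(=O)c4ccc(OCc5ccccc5)c(OC)c4)C3 | intermediate
21 | benzyl 1-O-benzyl-4,5-bis-O-[4-(benzyloxy)-3-methoxybenzoyl]quinate | O=C(OCc1ccccc1)[C@]3(OCc2ccccc2)C[C@@H](O)[C@@H](OC(=O)c4ccc(OCc5ccccc5)c(OC)c4)[C@H](OC(=O)c6ccc(OCc7ccccc7)c(OC)c6)C3 | intermediate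
22 | Burkinabin C (4,5-di-O-vanilloyl-(−)-quinic acid) | COc1cc(C(=O)O[C@@H]2[C@H](O)C[C@@](O)(C(=O)O)C[C@H]2OC(=O)c2ccc(O)c(OC)c2)ccc1O | target

**Step count and risks**
Total step count: 14. Longest linear sequence: 13 (steps 1–10 and 12–14; step 11 is a one-step side branch).

Steps most likely to fail:

1. Step 9. The cis/anti diastereoselectivity may erode (trans-diol formation), or the aldehydes may simply be reduced, or silyloxide may be lost from the ketyl. The fallback sets out from 12 and comes back at 14. Wittig methylenation (Ph3P=CH2, THF, −78 → 0 °C) should give the diene benzyl (2S,4R)-2-allyl-2-(benzyloxy)-4-[(tert-butyldimethylsilyl)oxy]hex-5-enoate F1. Ring-closing metathesis with the second-generation Grubbs catalyst RuCl2(=CHPh)(H2IMes)(PCy3) in CH2Cl2 at 40 °C closes the same C3–C4 linkage as the alkene of benzyl (1S,5R)-1-(benzyloxy)-5-[(tert-butyldimethylsilyl)oxy]cyclohex-3-ene-1-carboxylate F2. Dihydroxylation (OsO4 cat., NMO, acetone/H2O) from the face anti to the allylic silyloxy group should then give 14.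

2. Step 13. Regioselectivity may be insufficient (acylation at O3) or base may induce acyl migration. The fallback sets out from 20 and comes back at 21, and replaces catalyst control by a temporary O3 group placed through the axial-ester rule of cyclic orthoester hydrolysis. 2-Chloro-1,1,1-trimethoxyethane with CSA (cat.) in CH2Cl2 should give the cyclic orthoester benzyl 1-O-benzyl-5-O-[4-(benzyloxy)-3-methoxybenzoyl]-3,4-O-(2-chloro-1-methoxyethylidene)quinate F3. Aqueous AcOH should open it to the axial ester benzyl 1-O-benzyl-5-O-[4-(benzyloxy)-3-methoxybenzoyl]-3-O-(chloroacetyl)quinate F4. Acylation of the free equatorial O4–H with 17 (pyridine, DMAP cat., CH2Cl2) gives benzyl 1-O-benzyl-4,5-bis-O-[4-(benzyloxy)-3-methoxybenzoyl]-3-O-(chloroacetyl)quinate F5. Thiourea with NaHCO3 in EtOH/THF at 55 °C removes the chloroacetyl group selectively and returns 21.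

3. Step 1. Epoxide opening by the carboxylic acid dianion may be sluggish (proton transfer, low conversion), or the trityl ether may be lost during lactonisation. The fallback sets out from 2 and comes back at 4. Diethyl allylmalonate with NaOEt in EtOH at reflux should open the epoxide and lactonise in the same flask to ethyl (5R)-3-allyl-2-oxo-5-[(trityloxy)methyl]tetrahydrofuran-3-carboxylate F6. Krapcho dealkoxycarbonylation (LiCl, wet DMSO, 150 °C) then gives 4.

**Further compounds**
F1 | step 9 | benzyl (2S,4R)-2-allyl-2-(benzyloxy)-4-[(tert-butyldimethylsilyl)oxy]hex-5-enoate | O=C(OCc1ccccc1)[C@](OCc2ccccc2)(CC=C)C[C@@H](O[Si](C)(C)C(C)(C)C)C=C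
F2 | step 9 | benzyl (1S,5R)-1-(benzyloxy)-5-[(tert-butyldimethylsilyl)oxy]cyclohex-3-ene-1-carboxylate | O=C(OCc1ccccc1)[C@]3(OCc2ccccc2)CC=C[C@H](O[Si](C)(C)C(C)(C)C)C3
F3 | step 13 | benzyl 1-O-benzyl-5-O-[4-(benzyloxy)-3-methoxybenzoyl]-3,4-O-(2-chloro-1-methoxyethylidene)quinate | O=C(OCc1ccccc1)[C@]3(OCc2ccccc2)C[C@H]4OC(CCl)(OC)O[C@H]4[C@H](OC(=O)c5ccc(OCc6ccccc6)c(OC)c5)C3
F4 | step 13 | benzyl 1-O-benzyl-5-O-[4-(benzyloxy)-3-methoxybenzoyl]-3-O-(chloroacetyl)quinate | O=C(OCc1ccccc1)[C@]3(OCc2ccccc2)C[C@@H](OC(=O)CCl)[C@@H](O)[C@H](OC(=O)c4ccc(OCc5ccccc5)c(OC)c4)C3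
F5 | step 13 | benzyl 1-O-benzyl-4,5-bis-O-[4-(benzyloxy)-3-methoxybenzoyl]-3-O-(chloroacetyl)quinate | O=C(OCc1ccccc1)[C@]3(OCc2ccccc2)C[C@@H](OC(=O)CCl)[C@@H](OC(=O)c4ccc(OCc5ccccc5)c(OC)c4)[C@H](OC(=O)c6ccc(OCc7ccccc7)c(OC)c6)C3
F6 | step 1 | ethyl (5R)-3-allyl-2-oxo-5-[(trityloxy)methyl]tetrahydrofuran-3-carboxylate (C3 epimers) | CCOC(=O)C1(CC=C)C[C@H](COC(c2ccccc2)(c3ccccc3)c4ccccc4)OC1=O
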